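**Retrosynthetic overview**
- The target is the C-acyl isomer of two six-membered lactones. Cutting two C–C bonds of the cyclohexadienone ring (benzyl-bearing carbon to the enol carbon beside the quaternary centre; acetyl-bearing carbon to the ring C=O carbon) gives an aryl lactone (C20H24O5) and an enol lactone (C17H24O3) whose atoms add up exactly to the target (C37H48O8).
- Enabling feature: the ring C=O carbon lies 1,5 to a phenolic oxygen (O–C(aryl)–C(aryl)–CH2–C–C=O), so it can be stored as a dihydrocoumarin lactone. The acetyl oxygen lies 1,5 to the ring carbon on the other side of the quaternary centre, so that carbon can be stored as a pyran-2,4-dione enol lactone. The quaternary carbon has no α-hydrogen and travels unchanged.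
- Aryl lactone: phloroglucinol → hexanoyl ketone → lactone ring on the para hydroxyl (acrylic acid) → chromene ring (prenal), whose closure is forced onto the one remaining ortho hydroxyl.
- Enol lactone: tert-butyl 2-methylacetoacetate → geranylation of its chiral valine-ester enamine (quaternary stereocentre) → C-acetylation → enol lactonisation.
- Ring order: arene (purchased), temporary lactone ring, chromene ring; in the other branch the temporary pyrandione ring; last, the cyclohexadienone ring, closed while both lactones open.

Key step: step 8

Assumption: the lithiated enamine from L-valine tert-butyl ester in toluene/HMPA is taken to be alkylated on the face that gives the (S)-keto ester; if the opposite sense is found, the D-valine ester is used and nothing else changes.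

**Step 1**
Reactants: 1 phloroglucinol; 2 hexanoyl chloride
Product: 3 1-(2,4,6-trihydroxyphenyl)hexan-1-one
Conditions: AlCl3 (3.5 equiv), PhNO2, 0 → 60 °C; ice/aq. HCl work-up
Reagents that add atoms: none
Why: Friedel–Crafts C-acylation of the symmetric triphenol, where the first acyl group deactivates the ring so that mono-acylation is expected.

**Step 2**
Reactants: 3 1-(2,4,6-trihydroxyphenyl)hexan-1-one; 4 acrylic acid
Product: 5 6-hexanoyl-5,7-dihydroxy-3,4-dihydro-2H-chromen-2-one
Conditions: 4 (1.3 equiv), p-MeC6H4SO3H·H2O (0.2 equiv), PhMe, 110 °C, Dean–Stark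
Reagents that add atoms: none
Why: acid-catalysed Friedel–Crafts conjugate addition of one of the two equivalent free ring carbons to acrylic acid, followed by lactonisation, which should close on the para hydroxyl because it is the only one not held in the ketone chelate.

**Step 3**
Reactants: 5 6-hexanoyl-5,7-dihydroxy-3,4-dihydro-2H-chromen-2-one; 6 3-methylbut-2-enal
Product: 7 6-hexanoyl-5-hydroxy-8,8-dimethyl-3,4-dihydro-2H,8H-pyrano[2,3-h]chromen-2-one
Conditions: 6 (3 equiv), pyridine, 120 °C, sealed tube
Reagents that add atoms: none
Why: chromenylation (aldol-type condensation at the only free arene carbon, dehydration to the ortho-quinone methide, oxa-6π electrocyclisation); the lactone oxygen blocks one flank of that carbon, so the pyran ring can only close on the hydroxyl next to the ketone, which fixes the regiochemistry.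

**Step 4**
Reactants: 8 tert-butyl 2-methyl-3-oxobutanoate; 9 L-valine tert-butyl ester
Product: 10 tert-butyl (2Z)-3-{[(2S)-1-tert-butoxy-3-methyl-1-oxobutan-2-yl]amino}-2-methylbut-2-enoate
Conditions: BF3·OEt2 (cat.), PhH, reflux, Dean–Stark
Reagents that add atoms: none
Why: condensation of the ketone of the β-keto ester with the primary amine gives the hydrogen-bonded (Z)-enamino ester, which removes the labile stereocentre and installs the chiral controller.

**Step 5**
Reactants: 10 tert-butyl (2Z)-3-{[(2S)-1-tert-butoxy-3-methyl-1-oxobutan-2-yl]amino}-2-methylbut-2-enoate; 11 geranyl bromide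
Product: 13 tert-butyl (2S,4E)-2-acetyl-2,5,9-trimethyldeca-4,8-dienoate, via ketimine 12 (not isolated)
Conditions: LiN(i-Pr)2 (1.2 equiv), HMPA (3 equiv), PhMe, −78 °C; 11, −78 → −55 °C; then 10% aq. citric acid, 23 °C
Reagents that add atoms: water, O
Why: alkylation of the lithiated chiral enamine of an α-alkyl β-keto ester, in which lithium is held by the aza-enolate nitrogen and the valinate carbonyl, the isopropyl group shields one face and the allylic bromide enters from the other to set the quaternary centre as (S); mild acid then hydrolyses the ketimine and returns the auxiliary.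

**Step 6**
Reactants: 13 tert-butyl (2S,4E)-2-acetyl-2,5,9-trimethyldeca-4,8-dienoate; 14 acetyl chloride
Product: 15 tert-butyl (2S)-2-[(2E)-3,7-dimethylocta-2,6-dien-1-yl]-2-methyl-3,5-dioxohexanoate
Conditions: MgBr2·OEt2 (2.5 equiv), i-Pr2NEt (3 equiv), 14 (1.3 equiv), CH2Cl2, 0 → 23 °C
Reagents that add atoms: none
Why: soft enolisation and C-acylation of the only enolisable position (the methyl ketone) gives the 1,3-diketone as its magnesium chelate, and since no alkoxide is present the non-enolisable β-keto ester is not cleaved by a retro-Claisen reaction.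

**Step 7**
Reactants: 15 tert-butyl (2S)-2-[(2E)-3,7-dimethylocta-2,6-dien-1-yl]-2-methyl-3,5-dioxohexanoate
Product: 17 (3S)-3-[(2E)-3,7-dimethylocta-2,6-dien-1-yl]-3,6-dimethyl-2H-pyran-2,4(3H)-dione, via diketo acid 16 (not isolated)
Conditions: Me3SiOTf (3.5 equiv), 2,6-lutidine (5 equiv), CH2Cl2, 0 °C; cold aq. NaH2PO4 work-up; then DCC (1.2 equiv), CH2Cl2, 0 °C
Reagents that add atoms: none
Why: silyl triflate with lutidine turns the tert-butyl ester into the silyl ester with loss of isobutene under non-protic conditions that spare the geranyl alkenes, and after hydrolysis the carbodiimide-activated acid is captured by the enol oxygen of the diketone to give the six-membered enol lactone without touching the quaternary centre.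

**Step 8**
Reactants: 7 6-hexanoyl-5-hydroxy-8,8-dimethyl-3,4-dihydro-2H,8H-pyrano[2,3-h]chromen-2-one; 17 (3S)-3-[(2E)-3,7-dimethylocta-2,6-dien-1-yl]-3,6-dimethyl-2H-pyran-2,4(3H)-dione
Product: 19 (4R)-2-acetyl-4-[(2E)-3,7-dimethylocta-2,6-dien-1-yl]-6-[(8-hexanoyl-5,7-dihydroxy-2,2-dimethyl-2H-chromen-6-yl)methyl]-3,5-dihydroxy-4-methylcyclohexa-2,5-dien-1-one (CNP0319887.1), via acylated lactone 18 (not isolated)
Conditions: 7, LiN(SiMe3)2 (2.05 equiv), THF, −78 °C; 17 (1.1 equiv), −78 → −20 °C; LiN(SiMe3)2 (1.1 equiv), −20 → 40 °C; AcOH (4 equiv), 0 °C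
Reagents that add atoms: none
Why: Proposed new method: the lithium enolate of aryl lactone 7 (phenoxide already formed; the lactone methylene should be the most acidic C–H because the hexanoyl ketone is tied up as a chelated vinylogous carboxylate) attacks the enol-ester carbonyl of 17, whose ring opens to the β-diketonate of 18; the diketonate carbon then adds to the aryl-lactone carbonyl (directly, or after E1cB loss of the phenoxide to an acylketene) and expels the phenoxide, so that two lactones are traded for the carbocycle in a 6-exo-trig Claisen (Dieckmann-type) closure. The closest known reactions are the crossed Claisen acylation of lactone enolates by activated esters, the base-mediated Claisen cyclisation of 3,5,7-triketo esters to 2-acylcyclohexane-1,3,5-triones and the enol-ester-to-triketone acyl shift; what is new is their union in one pot on two lactones. No stereocentre is created: the quaternary carbon comes from 17, has no α-hydrogen and keeps its two acyl arms distinct (the lactone carbonyl becomes the enol carbon next to the benzyl-bearing carbon, the ring ketone becomes the enol carbon next to the acetyl-bearing carbon), its descriptor changes from S to R only through the priority rules, and the transient centre at C3 of 18 is lost on enolisation. Selectivity needed: attack at the lactone carbonyl of 17 rather than at its vinylogous-ester ketone or at C6, which the higher electrophilicity of the enol-ester carbonyl toward a hard lithium enolate at −78 °C should secure, and C- rather than O-closure, which follows because every O-acyl isomer is an activated ester that stays in equilibrium through the liberated phenoxide whereas the triketonate (pKa about 4) is the thermodynamic sink. The product is an isomer of 7 plus 17, so nothing has to be removed afterwards.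

**Compound list**
1 | phloroglucinol | Oc1cc(O)cc(O)c1 | starting material
2 | hexanoyl chloride | CCCCCC(Cl)=O | starting material
3 | 1-(2,4,6-trihydroxyphenyl)hexan-1-one | CCCCCC(=O)c1c(O)cc(O)cc1O | intermediate
4 | acrylic acid | C=CC(=O)O | starting material
5 | 6-hexanoyl-5,7-dihydroxy-3,4-dihydro-2H-chromen-2-one | CCCCCC(=O)c1c(O)cc2OC(=O)CCc2c1O | intermediate
6 | 3-methylbut-2-enal | CC(C)=CC=O | starting material
7 | 6-hexanoyl-5-hydroxy-8,8-dimethyl-3,4-dihydro-2H,8H-pyrano[2,3-h]chromen-2-one (dihydrocoumarin lactone fused to the 2,2-dimethylchromene) | CCCCCC(=O)c1c(O)c2CCC(=O)Oc2c2C=CC(C)(C)Oc12 | intermediate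
8 | tert-butyl 2-methyl-3-oxobutanoate (racemic) | CC(=O)C(C)C(=O)OC(C)(C)C | starting material
9 | L-valine tert-butyl ester | CC(C)[C@H](N)C(=O)OC(C)(C)C | starting material
10 | tert-butyl (2Z)-3-{[(2S)-1-tert-butoxy-3-methyl-1-oxobutan-2-yl]amino}-2-methylbut-2-enoate | C/C(N[C@@H](C(C)C)C(=O)OC(C)(C)C)=C(\C)C(=O)OC(C)(C)C | intermediate
11 | geranyl bromide, (2E)-1-bromo-3,7-dimethylocta-2,6-diene | CC(C)=CCC/C(C)=C/CBr | starting material
12 | ketimine of 13 with tert-butyl L-valinate, (S) at the quaternary carbon (not isolated) | CC(=N[C@@H](C(C)C)C(=O)OC(C)(C)C)[C@](C)(C/C=C(\C)CCC=C(C)C)C(=O)OC(C)(C)C | intermediate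
13 | tert-butyl (2S,4E)-2-acetyl-2,5,9-trimethyldeca-4,8-dienoate | CC(=O)[C@](C)(C/C=C(\C)CCC=C(C)C)C(=O)OC(C)(C)C | intermediate
14 | acetyl chloride | CC(Cl)=O | starting material
15 | tert-butyl (2S)-2-[(2E)-3,7-dimethylocta-2,6-dien-1-yl]-2-methyl-3,5-dioxohexanoate | CC(=O)CC(=O)[C@](C)(C/C=C(\C)CCC=C(C)C)C(=O)OC(C)(C)C | intermediate
16 | (2S)-2-[(2E)-3,7-dimethylocta-2,6-dien-1-yl]-2-methyl-3,5-dioxohexanoic acid (not isolated) | CC(=O)CC(=O)[C@](C)(C/C=C(\C)CCC=C(C)C)C(=O)O | intermediate
17 | (3S)-3-[(2E)-3,7-dimethylocta-2,6-dien-1-yl]-3,6-dimethyl-2H-pyran-2,4(3H)-dione | CC1=CC(=O)[C@](C)(C/C=C(\C)CCC=C(C)C)C(=O)O1 | intermediate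
18 | 3-{(2S)-2-[(2E)-3,7-dimethylocta-2,6-dien-1-yl]-2-methyl-3,5-dioxohexanoyl} derivative of 7, both epimers at C3 (not isolated) | CCCCCC(=O)c1c(O)c2CC(C(=O)[C@@](C)(C/C=C(\C)CCC=C(C)C)C(=O)CC(C)=O)C(=O)Oc2c2C=CC(C)(C)Oc12 | intermediate
19 | (4R)-2-acetyl-4-[(2E)-3,7-dimethylocta-2,6-dien-1-yl]-6-[(8-hexanoyl-5,7-dihydroxy-2,2-dimethyl-2H-chromen-6-yl)methyl]-3,5-dihydroxy-4-methylcyclohexa-2,5-dien-1-one (CNP0319887.1) | CCCCCC(=O)c1c(O)c(CC2=C(O)[C@@](C)(C/C=C(\C)CCC=C(C)C)C(O)=C(C(C)=O)C2=O)c(O)c2c1OC(C)(C)C=C2 | target

**Step count and risks**
Total step count: 8. Longest linear sequence: 5 steps (steps 4, 5, 6, 7, 8); the arene branch is steps 1, 2, 3, 8.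

Steps most likely to fail:

Step 8 (proposed new method). What may go wrong: removal of an α-proton of the hexanoyl ketone instead of the lactone proton; proton transfer from the acidic first adduct to unreacted enolate, which stalls the union; or a polyanion that resists the ring switch or closes through the enol oxygen. The fallback uses known chemistry, sets out from 7 and 17 and comes back at 19. The two bond formations are separated. The dilithio derivative of 7 (LiN(SiMe3)2, 2.05 equiv, THF, −78 °C) is added to 17 (1.5 equiv) at −78 °C and quenched cold with AcOH; this is a crossed Claisen acylation of a lactone enolate by an activated ester, and it should stop at acylated lactone 18, which is isolated. In a second flask 18 is treated with NaH (2.2 equiv) in THF at 0 → 40 °C, the plain base-mediated Claisen cyclisation of a 3,5,7-triketo aryl ester to a 2-acylcyclohexane-1,3,5-trione, which should give 19 after mild acidification. The fallback makes no compound outside the list (none, F0).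

Step 2. What may go wrong: slow conjugate addition of the ketone-deactivated arene, lactone closure on a chelated ortho hydroxyl instead of the para one, or Friedel–Crafts acylation leading to a chromanone. The fallback sets out from 3 and comes back at 5, and fixes the lactone oxygen by a tether. The para hydroxyl of 3 (the only non-chelated one) is esterified with propiolic acid (DCC, CH2Cl2, 0 °C) to give 3,5-dihydroxy-4-hexanoylphenyl prop-2-ynoate F1. Intramolecular hydroarylation (Pd(OAc)2 cat., CF3CO2H/CH2Cl2, 23 °C) at either equivalent ortho carbon should give 6-hexanoyl-5,7-dihydroxy-2H-chromen-2-one F2. Hydrogenation of the coumarin C3=C4 bond (H2, Pd/C (palladium metal on carbon), EtOAc) should then return 5.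

Step 7. What may go wrong: decarboxylation or retro-Claisen cleavage of the β-keto acid before the carbodiimide closes the enol lactone, or incomplete ester cleavage. The fallback sets out from 11 and comes back at 17, avoiding the acid altogether. Purchased 4-hydroxy-3,6-dimethyl-2H-pyran-2-one (CC1=CC(O)=C(C)C(=O)O1) is C-geranylated at C3 with 11 (Pd(PPh3)4 5 mol%, DBU, THF, 23 °C); this is a Tsuji–Trost allylation in which any O-allyl ether is re-ionised to the C-allyl product, and it should give racemic 3-[(2E)-3,7-dimethylocta-2,6-dien-1-yl]-3,6-dimethyl-2H-pyran-2,4(3H)-dione F3. Preparative chiral supercritical-fluid chromatography should then deliver 17, and the (3R)-enantiomer F4 is set aside.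

**Further compounds**
F0 | step 8 | none | none
F1 | step 2 | 3,5-dihydroxy-4-hexanoylphenyl prop-2-ynoate | CCCCCC(=O)c1c(O)cc(OC(=O)C#C)cc1O
F2 | step 2 | 6-hexanoyl-5,7-dihydroxy-2H-chromen-2-one | CCCCCC(=O)c1c(O)cc2OC(=O)C=Cc2c1O
F3 | step 7 | racemic 3-[(2E)-3,7-dimethylocta-2,6-dien-1-yl]-3,6-dimethyl-2H-pyran-2,4(3H)-dione | CC1=CC(=O)C(C)(C/C=C(\C)CCC=C(C)C)C(=O)O1
F4 | step 7 | (3R)-3-[(2E)-3,7-dimethylocta-2,6-dien-1-yl]-3,6-dimethyl-2H-pyran-2,4(3H)-dione | CC1=CC(=O)[C@@](C)(C/C=C(\C)CCC=C(C)C)C(=O)O1
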